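**Assumption:** The target SMILES has no stereocentres and no stereodescriptor on the C3–C3' axis, so "single enantiomer" requires no stereocontrol. If the hindered axis is configurationally stable, the product is obtained as the racemate.

## Retrosynthetic overview

1. The target is a C2-symmetric dimer, so the only strategic disconnection is the C3–C3' bond, giving two identical 3-haloflavone halves (reductive homocoupling).
2. 3-Iodoflavone comes from flavone by C3–H iodination; C3 is the nucleophilic α-carbon of the vinylogous ester.
3. Both chromen-4-one rings are already present in commercial flavone, so no ring is formed in the route; the order is iodination, then C3–C3' coupling.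

## Route

**Step 1**
Reactants: **1** flavone (2-phenyl-4H-chromen-4-one); **2** iodine
Product: **3** 3-iodoflavone (3-iodo-2-phenyl-4H-chromen-4-one)
Conditions: I2 (1.2 equiv), CAN (1.1 equiv), dry MeCN, 60–65 °C, 6–12 h; aq. Na2S2O3 work-up
Reagents that add atoms: iodine, II
Why: CAN-mediated oxidative electrophilic iodination (SEAr-type) delivers "I+" to C3, the only enol-ether-like nucleophilic carbon; the benzo ring and 2-phenyl ring are deactivated or unactivated and are untouched. No stereocentre is formed.

**Step 2**
Reactants: **3** 3-iodoflavone (2 molecules)
Product: **4** 3,3'-biflavone (2,2'-diphenyl-4H,4'H-[3,3'-bichromene]-4,4'-dione), the target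
Conditions: activated Cu bronze (5–10 equiv), dry degassed DMF, 150 °C, Ar, 6–12 h; filter through Celite, aq. NH4OH wash
Reagents that add atoms: none
Why: Classical Ullmann reductive homocoupling. The C3–I bond is an electron-poor vinyl/aryl-type iodide flanked by a carbonyl, which favours organocopper formation and coupling; the chromone carbonyl and enol ether are inert to Cu(0). No stereocentre is formed and the axis is not controlled.

## Checks made

- Structure: the target is two 2-phenylchromen-4-one units joined C3–C3', which is what the route produces.
- Atom balance: **1** C15H10O2 → **3** C15H9IO2 → **4** C30H18O4 (2 × C15H9O2, M = 442.5). Every atom is accounted for.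
- Functional group survival: there are no protecting groups and no sensitive groups. The γ-pyrone survives CAN/I2 and Cu/DMF; strongly basic aqueous conditions, which would open the pyrone, are avoided.
- Stereochemistry: nothing to set or scramble.

## Compound list

1 | flavone (2-phenyl-4H-chromen-4-one) | O=c1cc(-c2ccccc2)oc2ccccc12 | starting material
2 | iodine | II | starting material (reagent)
3 | 3-iodoflavone (3-iodo-2-phenyl-4H-chromen-4-one) | O=c1c(I)c(-c2ccccc2)oc2ccccc12 | intermediate
4 | 3,3'-biflavone | O=c1c(-c2c(-c3ccccc3)oc3ccccc3c2=O)c(-c2ccccc2)oc2ccccc12 | target

## Summary

Total step count: 2. Longest linear sequence: 2.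

Steps most likely to fail (the route has only two steps, so the two failure modes of Step 2 are listed separately):

1. **Step 2, low conversion from steric hindrance.** The new bond is a tetra-ortho-substituted biaryl-type bond. Fallback: form the C3–C3' bond before the rings exist. Oxidatively dimerise 1-(2-hydroxyphenyl)-3-phenylpropane-1,3-dione (from 2'-hydroxyacetophenone by Baker–Venkataraman) at its central carbon with I2/base or CAN to give the tetraketone, then perform a double acid cyclodehydration (H2SO4/AcOH) to give **4**.
2. **Step 2, hydro-deiodination back to flavone instead of coupling.** Fallback: switch from reductive homocoupling to cross-coupling. Convert half of **3** to the flavone-3-boronic ester (Miyaura borylation with B2pin2) and join it to the remaining **3** by Suzuki–Miyaura coupling (Pd(OAc)2/SPhos, K3PO4, toluene/H2O).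
3. **Step 1, incomplete or unselective iodination of unactivated flavone.** Fallback: build the iodinated ring de novo. Prepare 1-(2-methoxyphenyl)-3-phenylprop-2-yn-1-one from 2-methoxybenzoyl chloride and phenylacetylene (acyl Sonogashira), then carry out ICl-induced iodocyclisation with loss of MeCl (CH2Cl2, −78 °C to rt) to give **3** directly.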